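What the midnight reading at 90.0 min left in this flask was 0% target and 0% starting material, so I built my note for the colleague taking over the bench on the early readings.

| flask | starting material | catalyst | remark | time |
|---|---|---|---|---|
| midnight | 0.50 M (fed, over 1.5 min) | 10 mM | the very flask that is asked about, followed so far |  |
| flask | 0.50 M (fed, over 1.5 min) | 10 mM |  | 4.0 h |

midnight run (percent of the starting material charged)

| time / min | target / % | starting material / % |
|---|---|---|
| 1.00 | 2 | 53 |
| 3.00 | 13 | 59 |
| 10.0 | 6 | 33 |
| 30.0 | 3 | 6 |
| 90.0 | 0 | 0 |

(each reading ± 1.5 percentage points)

- percentages count the whole charge, also what has not yet gone in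

* time up to 4.0 h at which target stands highest
* the amount of target, in percent of the starting material charged, at that time
* the first time at which target reaches 10%, in the same percent, in min

The catalyst was the reagent charged in the smaller amount, so I wrote its balance first and took as my yardstick the catalyst charged as a fraction of the starting material charged, which I called the catalyst share, 2.00%. Any amount in percent of the charge, divided by that share, gives its catalyst equivalents. At 3.00 min, with the feed over, the readings gave:

target: 13% / 2.00% = 6.50 catalyst equivalents

unaccounted for: 28 percentage points / 2.00% = 14.0 catalyst equivalents

Both stood above one , so I wrote that, counting one molecule on each catalyst, the catalyst could hold 2.00% of the charge, less than either amount . I told my colleague to take the target near 3.00 min, where I expected a peak a little above that reading, to expect none by 4.0 h, and to leave the catalyst charge alone, since this run showed one charge.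

The forecast gave 13.5% at 0.058 h and 10% at 2.2 min, saying “The maximum therefore falls just after dosing ends”.

The flask gave 14.3% at 0.0626 h, and reached 10% at 1.82 min.

    starting material ⇌ target (K = 0.260, k = 0.00250 s⁻¹)
    target ⇌ isomer of the product (K = 0.330, k = 0.00200 s⁻¹)
    catalyst ⇌ dormant form (K = 0.430, k = 0.00360 s⁻¹)
    isomer of the product + catalyst ⇌ starting material + catalyst, rate k4*[catalyst]*[isomer of the product] forward; the back reaction follows from the equilibrium constant (k = 5.10 L mol⁻¹ s⁻¹)
    starting material → uncatalysed product (k = 0.00210 s⁻¹)

At that best time in this flask uncatalysed product stood at 26.3%, or 13.2 catalyst equivalents, and target at 7.15. In the neighbour flask, with a quarter of the catalyst, 0.0025 M, target stood highest at 14.0%, which is 27.9 catalyst equivalents there.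

The readings were generated by integration for substances that don't exist, noise included.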